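The numbering below is that of 1-oxaspiro[2.4]hept-6-en-5-one. The route rests on cutting C3–C4, the bond between the two adjacent fully substituted carbons, together with O1–C2 of the oxirane. C3 is both the aldol carbon β to the C5 ketone and the carbinol carbon of a chlorohydrin. One base-triggered cascade under a chiral ammonium cation (C4 enolate to C3 ketone, then C3 alkoxide to CH2Cl) should therefore close the cyclopentenone and the spiro-oxirane and set both stereocentres together. The precursor is an open-chain cis-ene-dione chloromethyl ketone with no lasting stereocentre. Its C6=C7 geometry is inherited from a pulvinone-type 5-ylidenebutenolide that chloromethyllithium opens.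

Key step: step 7

Assumption: the sense of induction of the ammonium salt cannot be derived from precedent. Of the cinchonine- and cinchonidine-derived salts, the pseudoenantiomer used is the one that favours the (3R,4R) series, and the configuration is to be secured by X-ray or CD analysis.

Step 1
Reactants: 1 4-methoxyfuran-2(5H)-one
Product: 2 3-bromo-4-methoxyfuran-2(5H)-one
Conditions: NBS, MeCN, rt, dark
Reagents that add atoms: N-bromosuccinimide, O=C1CCC(=O)N1Br
Why: Electrophilic bromination of a vinylogous carbonate: C3 is the nucleophilic β-carbon of the ring enol ether and the only vinylic C–H, and polar conditions without light should keep radical bromination at C5 out.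

Step 2
Reactants: 2 3-bromo-4-methoxyfuran-2(5H)-one; 3 [4-(tert-butyldimethylsilyloxy)phenyl]boronic acid
Product: 4 3-[4-(tert-butyldimethylsilyloxy)phenyl]-4-methoxyfuran-2(5H)-one
Conditions: Pd(PPh3)4 (5 mol %), K2CO3, toluene/EtOH/H2O, 80 °C
Reagents that add atoms: none
Why: Suzuki–Miyaura coupling of an α-bromo-β-alkoxybutenolide, an established way to 3-aryltetronates, under carbonate conditions that the lactone and the aryl silyl ether should tolerate.

Step 3
Reactants: 4 3-[4-(tert-butyldimethylsilyloxy)phenyl]-4-methoxyfuran-2(5H)-one; 5 4-(tert-butyldimethylsilyloxy)benzaldehyde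
Product: 7 5-{hydroxy[4-(tert-butyldimethylsilyloxy)phenyl]methyl}-3-[4-(tert-butyldimethylsilyloxy)phenyl]-4-methoxyfuran-2(5H)-one (racemic diastereomer mixture), via lithium furanolate 6 (not isolated)
Conditions: LDA, THF, −78 °C; then 5; AcOH quench at −78 °C
Reagents that add atoms: none
Why: Vinylogous aldol addition: LDA removes a C5 proton to give furanolate 6, which attacks aromatic aldehydes through C5 as in pulvinone syntheses, and since both new stereocentres are erased in steps 4 and 5 no control is needed while the cold acidic quench should prevent elimination.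

Step 4
Reactants: 7 5-{hydroxy[4-(tert-butyldimethylsilyloxy)phenyl]methyl}-3-[4-(tert-butyldimethylsilyloxy)phenyl]-4-methoxyfuran-2(5H)-one
Product: 8 5-[4-(tert-butyldimethylsilyloxy)benzoyl]-3-[4-(tert-butyldimethylsilyloxy)phenyl]-4-methoxyfuran-2(5H)-one
Conditions: Dess–Martin periodinane, CH2Cl2, 0 °C to rt
Reagents that add atoms: none
Why: Dess–Martin oxidation of a secondary benzylic alcohol, neutral enough to spare the silyl ethers, the enol ether and the base-sensitive 5-acylbutenolide.

Step 5
Reactants: 8 5-[4-(tert-butyldimethylsilyloxy)benzoyl]-3-[4-(tert-butyldimethylsilyloxy)phenyl]-4-methoxyfuran-2(5H)-one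
Product: 10 5-{methoxy[4-(tert-butyldimethylsilyloxy)phenyl]methylidene}-3-[4-(tert-butyldimethylsilyloxy)phenyl]-4-methoxyfuran-2(5H)-one (E/Z mixture), via dimethyl ketal 9 (not isolated)
Conditions: HC(OMe)3, CSA (cat.), MeOH/CH2Cl2, 40 °C
Reagents that add atoms: trimethyl orthoformate, COC(OC)OC
Why: Acid-catalysed ketalisation with an orthoester followed by loss of methanol (enol ether formation), driven by conjugation of the new C=C bond with the butenolide and regiodefined because only the ketone carbon can carry the ketal; the alkene geometry is of no consequence because it is lost in step 6.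

Step 6
Reactants: 10 5-{methoxy[4-(tert-butyldimethylsilyloxy)phenyl]methylidene}-3-[4-(tert-butyldimethylsilyloxy)phenyl]-4-methoxyfuran-2(5H)-one
Product: 12 (E)-6-chloro-1,3-dimethoxy-1,4-bis[4-(tert-butyldimethylsilyloxy)phenyl]hex-3-ene-2,5-dione (the two acyl groups cis; racemic at C1), via lithium hemiketal alkoxide 11 (not isolated)
Conditions: ClCH2I, MeLi·LiBr, THF/Et2O, −78 °C; AcOH/THF quench at −78 °C; work-up at pH 5
Reagents that add atoms: chloroiodomethane, ClCI
Why: Homologation of an ester to an α-chloroketone with a halomethyllithium carbenoid made by iodine–lithium exchange in the presence of the substrate: 1,2-addition to the enol-lactone carbonyl gives alkoxide 11, which should persist at −78 °C, and protonation with ring–chain tautomerism releases 12 with its two acyl groups cis because they were ring members of 10.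

Step 7
Reactants: 12 (E)-6-chloro-1,3-dimethoxy-1,4-bis[4-(tert-butyldimethylsilyloxy)phenyl]hex-3-ene-2,5-dione
Product: 14 (3R,4R)-4,6-dimethoxy-4,7-bis[4-(tert-butyldimethylsilyloxy)phenyl]-1-oxaspiro[2.4]hept-6-en-5-one, via chlorohydrin alkoxide 13 (not isolated)
Conditions: N-[4-(trifluoromethyl)benzyl]cinchoninium or -cinchonidinium bromide (10 mol %, the pseudoenantiomer that gives the (3R,4R) product being chosen by trial), Cs2CO3 (solid), toluene, −20 °C
Reagents that add atoms: none
Why: Proposed new method: solid carbonate removes the most acidic proton of 12 (C1–H, at once benzylic, α-keto and α-methoxy, and several pK units below the CH2Cl protons, which flank a vinylogous-ester carbonyl), the enolate paired with the chiral ammonium ion adds through carbon to the chloromethyl ketone that the cis-alkene holds next to it, and alkoxide 13 expels chloride. The closest known reaction types are the base-induced aldol closure of cis-ene-diones to 4-hydroxycyclopent-2-enones, the addition of ketone enolates to α-chloroketones with oxirane closure, and the cinchona phase-transfer Darzens reaction, in which a reversible aldol step is followed by catalyst-controlled closure of one chlorohydrin alkoxide; what is new is their merger under a chiral cation at a bond between two fully substituted carbons. The carbocycle closes by a 5-(enolendo)-exo-trig aldol addition, best seen as a conrotatory 4π closure of the 2-oxidopentadienyl array and routinely observed for 1,4-dicarbonyl compounds although the ring-closure rules formally disfavour it, and the oxirane closes 3-exo-tet with retention at the carbinol carbon. The relative configuration follows from reversible aldolisation without a chelating metal, because the alkoxide with CH2Cl anti to the aryl group on the neighbouring carbon and C–O(−) anti to C–OMe is the least crowded and least dipole-opposed, and it is the one that leads to the oxirane oxygen trans to OMe as in the target. The absolute configuration is set by the cation, whose C9 hydroxyl group and shielded N+ face should bind one enantiomer of the equilibrating alkoxide and speed up its closure, a dynamic kinetic resolution fed by retro-aldol. The step needs aldol/oxirane closure to outrun six-ring C- or O-alkylation at CH2Cl, which the fast 3-exo-tet closure of a tertiary alkoxide, the hindered enolate carbon and the weak SN2 activation by the electron-rich ketone next to CH2Cl should secure.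

Step 8
Reactants: 14 (3R,4R)-4,6-dimethoxy-4,7-bis[4-(tert-butyldimethylsilyloxy)phenyl]-1-oxaspiro[2.4]hept-6-en-5-one
Product: 15 (3R,4R)-4,7-bis(4-hydroxyphenyl)-4,6-dimethoxy-1-oxaspiro[2.4]hept-6-en-5-one (CNP0504072.1)
Conditions: TBAF, AcOH, THF, 0 °C
Reagents that add atoms: none
Why: Fluoride-induced cleavage of aryl silyl ethers, buffered with acetic acid so that no phenoxide or alkoxide is present that could open the vinyl oxirane or expel the benzylic methoxy group, and without effect on either stereocentre.

Compound list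
1 | 4-methoxyfuran-2(5H)-one | COC1=CC(=O)OC1 | starting material
2 | 3-bromo-4-methoxyfuran-2(5H)-one | COC1=C(Br)C(=O)OC1 | intermediate
3 | [4-(tert-butyldimethylsilyloxy)phenyl]boronic acid | CC(C)(C)[Si](C)(C)Oc1ccc(cc1)B(O)O | starting material
4 | 3-[4-(tert-butyldimethylsilyloxy)phenyl]-4-methoxyfuran-2(5H)-one | COC1=C(C(=O)OC1)c1ccc(O[Si](C)(C)C(C)(C)C)cc1 | intermediate
5 | 4-(tert-butyldimethylsilyloxy)benzaldehyde | CC(C)(C)[Si](C)(C)Oc1ccc(C=O)cc1 | starting material
6 | lithium 3-[4-(tert-butyldimethylsilyloxy)phenyl]-4-methoxyfuran-2-olate | [Li+].[O-]c1occ(OC)c1-c1ccc(O[Si](C)(C)C(C)(C)C)cc1 | intermediate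
7 | 5-{hydroxy[4-(tert-butyldimethylsilyloxy)phenyl]methyl}-3-[4-(tert-butyldimethylsilyloxy)phenyl]-4-methoxyfuran-2(5H)-one, racemic diastereomer mixture | COC1=C(c2ccc(O[Si](C)(C)C(C)(C)C)cc2)C(=O)OC1C(O)c1ccc(O[Si](C)(C)C(C)(C)C)cc1 | intermediate
8 | 5-[4-(tert-butyldimethylsilyloxy)benzoyl]-3-[4-(tert-butyldimethylsilyloxy)phenyl]-4-methoxyfuran-2(5H)-one, racemic | COC1=C(c2ccc(O[Si](C)(C)C(C)(C)C)cc2)C(=O)OC1C(=O)c1ccc(O[Si](C)(C)C(C)(C)C)cc1 | intermediate
9 | 5-{dimethoxy[4-(tert-butyldimethylsilyloxy)phenyl]methyl}-3-[4-(tert-butyldimethylsilyloxy)phenyl]-4-methoxyfuran-2(5H)-one | COC1=C(c2ccc(O[Si](C)(C)C(C)(C)C)cc2)C(=O)OC1C(OC)(OC)c1ccc(O[Si](C)(C)C(C)(C)C)cc1 | intermediate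
10 | 5-{methoxy[4-(tert-butyldimethylsilyloxy)phenyl]methylidene}-3-[4-(tert-butyldimethylsilyloxy)phenyl]-4-methoxyfuran-2(5H)-one, E/Z mixture | COC1=C(c2ccc(O[Si](C)(C)C(C)(C)C)cc2)C(=O)OC1=C(OC)c1ccc(O[Si](C)(C)C(C)(C)C)cc1 | intermediate
11 | lithium 2-(chloromethyl)-4-methoxy-5-{methoxy[4-(tert-butyldimethylsilyloxy)phenyl]methylidene}-3-[4-(tert-butyldimethylsilyloxy)phenyl]-2,5-dihydrofuran-2-olate | [Li+].[O-]C1(CCl)OC(=C(OC)c2ccc(O[Si](C)(C)C(C)(C)C)cc2)C(OC)=C1c1ccc(O[Si](C)(C)C(C)(C)C)cc1 | intermediate
12 | (E)-6-chloro-1,3-dimethoxy-1,4-bis[4-(tert-butyldimethylsilyloxy)phenyl]hex-3-ene-2,5-dione, acyl groups cis, racemic at C1 | ClCC(=O)/C(c1ccc(O[Si](C)(C)C(C)(C)C)cc1)=C(/OC)C(=O)C(OC)c1ccc(O[Si](C)(C)C(C)(C)C)cc1 | intermediate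
13 | (4S,5R)-4-(chloromethyl)-2,5-dimethoxy-4-oxido-3,5-bis[4-(tert-butyldimethylsilyloxy)phenyl]cyclopent-2-en-1-one, ion pair with the catalyst cation (the anion is drawn) | COC1=C(c2ccc(O[Si](C)(C)C(C)(C)C)cc2)[C@@]([O-])(CCl)[C@](OC)(c2ccc(O[Si](C)(C)C(C)(C)C)cc2)C1=O | intermediate
14 | (3R,4R)-4,6-dimethoxy-4,7-bis[4-(tert-butyldimethylsilyloxy)phenyl]-1-oxaspiro[2.4]hept-6-en-5-one | COC1=C(c2ccc(O[Si](C)(C)C(C)(C)C)cc2)[C@@]2(CO2)[C@](OC)(c2ccc(O[Si](C)(C)C(C)(C)C)cc2)C1=O | intermediate
15 | (3R,4R)-4,7-bis(4-hydroxyphenyl)-4,6-dimethoxy-1-oxaspiro[2.4]hept-6-en-5-one | COC1=C(c2ccc(O)cc2)[C@@]2(CO2)[C@](OC)(c2ccc(O)cc2)C1=O | target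

Total step count: 8. Longest linear sequence: 8 steps (1 to 15); 3 and 5 are bought and enter directly.

Steps most likely to fail

1. Step 7 (Proposed new method). The chiral cation may discriminate too weakly between the equilibrating enantiomeric alkoxides. The enolate may also be drained by alkylation at CH2Cl or by enolisation on the chloromethyl side. The fallback replaces asymmetric catalysis by classical resolution, with every bond formed by a known uncatalysed reaction type (aldol closure of a cis-ene-dione, oxirane closure of a chlorohydrin alkoxide, esterification, methanolysis). It sets out from 12.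
   - Cs2CO3 with tetrabutylammonium bromide in toluene should give the racemic trans-configured silyl-protected spiro-epoxide F1.
   - TBAF/AcOH should give the racemic bisphenol F2.
   - (1S)-Camphanic chloride, Et3N and DMAP should give the (3R,4R)-bis-camphanate F3 and the (3S,4S)-bis-camphanate F4. These are separated by crystallisation or chromatography and assigned by X-ray analysis against the known auxiliary.
   - K2CO3 in MeOH at 0 °C on the (3R,4R)-bis-camphanate comes back to the route at 15.

2. Step 6. Alkoxide 11 may collapse early, which would lead to a second carbenoid addition or to uncontrolled racemic cyclisation. Methyllithium may also attack the substrate directly. The fallback replaces the carbenoid by a stabilised ylide and sets out from 10.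
   - One equivalent of dimethylsulfoxonium methylide (Me3S(O)I, KOtBu, THF) should acylate at the enol-lactone carbonyl.
   - Internal proton transfer from the acidic CH2 to the released enolate should give the β-keto sulfoxonium ylide F5, which cannot add a second time or cyclise.
   - One equivalent of HCl in THF should displace dimethyl sulfoxide and come back to the route at 12.

3. Step 5. The aryl silyl groups may be lost under acid, or ketalisation of a hindered, electron-rich aryl ketone may be sluggish. The fallback avoids both the ketone and acid. It sets out from 7.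
   - MsCl/Et3N should give the benzylic mesylate F6.
   - Excess Et3N or DBU should eliminate it to the (Z)-5-arylidene tetronate F7.
   - NBS in MeOH should add bromine at C5 and methanol at the benzylic carbon to give the bromo ether F8.
   - DBU should remove HBr and come back to the route at 10.

Further compounds
F1 | step 7 | racemic trans-4,6-dimethoxy-4,7-bis[4-(tert-butyldimethylsilyloxy)phenyl]-1-oxaspiro[2.4]hept-6-en-5-one | COC1=C(c2ccc(O[Si](C)(C)C(C)(C)C)cc2)C2(CO2)C(OC)(c2ccc(O[Si](C)(C)C(C)(C)C)cc2)C1=O
F2 | step 7 | racemic trans-4,7-bis(4-hydroxyphenyl)-4,6-dimethoxy-1-oxaspiro[2.4]hept-6-en-5-one | COC1=C(c2ccc(O)cc2)C2(CO2)C(OC)(c2ccc(O)cc2)C1=O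
F3 | step 7 | bis[(1S,4R)-camphanate] of the (3R,4R)-bisphenol | COC1=C(c2ccc(OC(=O)[C@@]34CC[C@@](C)(C(=O)O3)C4(C)C)cc2)[C@@]2(CO2)[C@](OC)(c2ccc(OC(=O)[C@@]34CC[C@@](C)(C(=O)O3)C4(C)C)cc2)C1=O
F4 | step 7 | bis[(1S,4R)-camphanate] of the (3S,4S)-bisphenol | COC1=C(c2ccc(OC(=O)[C@@]34CC[C@@](C)(C(=O)O3)C4(C)C)cc2)[C@]2(CO2)[C@@](OC)(c2ccc(OC(=O)[C@@]34CC[C@@](C)(C(=O)O3)C4(C)C)cc2)C1=O
F5 | step 6 | (E)-6-(dimethyloxosulfaniumyl)ylide of 1,3-dimethoxy-1,4-bis[4-(tert-butyldimethylsilyloxy)phenyl]hex-3-ene-2,5-dione | CS(C)(=O)=CC(=O)/C(c1ccc(O[Si](C)(C)C(C)(C)C)cc1)=C(/OC)C(=O)C(OC)c1ccc(O[Si](C)(C)C(C)(C)C)cc1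
F6 | step 5 | 5-{(methylsulfonyloxy)[4-(tert-butyldimethylsilyloxy)phenyl]methyl}-3-[4-(tert-butyldimethylsilyloxy)phenyl]-4-methoxyfuran-2(5H)-one | COC1=C(c2ccc(O[Si](C)(C)C(C)(C)C)cc2)C(=O)OC1C(OS(C)(=O)=O)c1ccc(O[Si](C)(C)C(C)(C)C)cc1
F7 | step 5 | (Z)-5-[4-(tert-butyldimethylsilyloxy)benzylidene]-3-[4-(tert-butyldimethylsilyloxy)phenyl]-4-methoxyfuran-2(5H)-one | COC1=C(c2ccc(O[Si](C)(C)C(C)(C)C)cc2)C(=O)O/C1=C\c1ccc(O[Si](C)(C)C(C)(C)C)cc1
F8 | step 5 | 5-bromo-5-{methoxy[4-(tert-butyldimethylsilyloxy)phenyl]methyl}-3-[4-(tert-butyldimethylsilyloxy)phenyl]-4-methoxyfuran-2(5H)-one | COC1=C(c2ccc(O[Si](C)(C)C(C)(C)C)cc2)C(=O)OC1(Br)C(OC)c1ccc(O[Si](C)(C)C(C)(C)C)cc1
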